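The numbers in the tables are calculated for an exercise; scatter was added.

Product counted in millimolar rather than percent shows what the catalyst delivers, and the midnight flask and the autumn run share their free catalyst but not their substrate.

| setting | midnight | autumn | flask |
|---|---|---|---|
| substrate | 0.050 M | 0.10 M | 0.050 M |
| free catalyst | 1.2 mM | 1.2 mM | 1.2 mM |
| remark | the very flask that is asked about, followed so far | run made earlier |  |
| time |  |  | 25 h |

| run | time / h | product / % | substrate / % |
|---|---|---|---|
| midnight | 6.00 | 32 | 68 |
| midnight | 8.00 | 38 | 59 |
| midnight | 10.0 | 47 | 49 |
| midnight | 12.0 | 54 | 46 |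
| autumn | 6.00 | 18 | 82 |
| autumn | 8.00 | 22 | 77 |
| autumn | 12.0 | 28 | 69 |
| autumn | 20.0 | 44 | 59 |
| autumn | 25.0 | 48 | 55 |

(readings scatter by 1.5 percentage points)

1. the best time, 25 h at the latest, for product
2. the amount of product, in percent of the substrate charged, at that time
3. the first time at which product reaches 57%, in the same percent

Take the run in slow motion. Over the first 6.00 h, the midnight flask makes product at 2.67 mM h⁻¹ on average. By 12.0 h it holds 27.0 mM, and autumn, with twice the substrate, holds 28.0 mM: as read, within the scatter, this looks close to zero order in substrate. From 12.0 h to 25.0 h, autumn makes 1.54 mM h⁻¹ on average, slower than the 3.00 mM h⁻¹ of its own first 6.00 h. Yet autumn still holds 55.0 mM of substrate at its end, more than midnight's whole charge of 0.050 M. I read that as the catalyst weakening (deactivation).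

So I carry the catalyst's output, the product in millimolar that this charge of catalyst has made by 25.0 h in the autumn run, as read: 48.0 mM. Set against the midnight flask's charge, that reading is 96.0%. I expect to land below it, since midnight's substrate at 12.0 h is 23.0 mM, a third of autumn's. By my own reckoning, going on from the midnight reading at 12.0 h at autumn's late rate, the 28.5 mM asked for comes at about 13.0 h.

The forecast puts the best time at 25 h, on the ground that “product is not being lost”, with 78% there; it has 57% reached at 13.4 h, later than my 13.0 h.

The flask gives 81.1% at 25.0 h and reaches 57% at 13.4 h, so the forecast stands within its margins.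

    substrate + free catalyst → catalyst intermediate A (k = 0.0590 M⁻¹ s⁻¹)
    catalyst intermediate A → catalyst intermediate B (k = 0.00140 s⁻¹)
    2 catalyst intermediate A → spent catalyst (k = 0.0280 M⁻¹ s⁻¹)
    catalyst intermediate B → free catalyst + product (k = 0.00440 s⁻¹)

At 25.0 h substrate still stands at 17.3%, so the flask stops on the clock, not on an empty charge. Its output is 40.5 mM, below the carried 48.0 mM.

On the neighbour flask with 0.20 M of substrate, the carried output gives 24.0% of that charge. The computed result is 24.4%, with substrate at 75.0%.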